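You get no rate constants for these flasks, so you start from Friday's readings and a bench rule.

| flask | starting material | reagent | remark | time |
|---|---|---|---|---|
| Friday's | 0.030 M (in portions, 2) | 0.70 equiv | run made earlier; portions every 8.0 min |  |
| cedar | 0.020 M | 0.700 equiv | everything together at the start | 60 min |
| birch | 0.020 M (in portions, 2) | 0.700 equiv | the portions of starting material follow each other after 8.0 min, the first at the start | 15 min |

Friday's run (percent of the starting material charged)

| time / min | target / % | starting material / % |
|---|---|---|
| 0.333 | 13 | 35 |
| 0.667 | 20 | 31 |
| 1.33 | 26 | 24 |
| 2.50 | 33 | 16 |
| 5.00 | 35 | 13 |

(standard deviation of a reading: 1.5 percentage points)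



1. the winner by amount of target, in percent of the starting material charged; "neither" if no more than 2 percentage points parts them (cedar / birch / neither)
2. how much target is there at the end, in percent of the starting material charged: cedar
3. how much target is there at the end, in percent of the starting material charged: birch

The rule: a plateau is a yield. Friday's target stands at 35 % from 0.70 equiv of reagent, a share of 50.0 %, so about half of the reagent became target. Birch has Friday's ratio of reagent to portion, so the rule gives birch 35.0 %. Cedar offers the reagent twice as much starting material at the start, so its share should be higher, with a ceiling of 0.700 of the charge in target. I take the middle, 52.5 %.

The rule stops where the readings stop. Friday ends at 5.00 min, and birch is read 3.00 times as late, cedar 12.0 times.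

So join the two ends. Friday's target plus starting material slips by 3 percentage points between 0.667 min and 5.00 min. I charge that slip to the target, whose mean over the stretch is 27.5 %. This gives the balance half-life of the target, 27.5 min: the time in which the target would halve at the rate of that slip. It is a weak reading, since the slip carries a scatter of 3 points.

Counting decay from 5.00 min, I expect 13.1 % in cedar and 27.2 % in birch. On these two estimates birch leads by 14 points, against a margin of 2 points, so I say birch.

The forecast gives 47 % for cedar and 34 % for birch, so cedar wins, on the ground that “the target survives”.

The flasks give 17.9 % for cedar and 33.6 % for birch, so birch wins.

    2 reagent → side product (k = 19.0 M⁻¹ min⁻¹)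
    starting material + reagent → target (k = 56.0 M⁻¹ min⁻¹)
    target → over-reaction product (k = 0.0190 min⁻¹)

Cedar holds reagent at 0 % and starting material at 45.2 % from 30.0 min on, while its target falls from 31.7 % to 17.9 % by 60.0 min; the balance half-life predicts 14.9 %. In birch at 15.0 min, the rate at which target is made over the rate at which it is used up is 0.0464, and the target's half-life by the step to over-reaction product is 36 min, longer than my balance half-life. For birch read at 25 min the balance half-life predicts 26.1 %, and that flask holds 27.8 %.

All runs come from a simulation for an exercise, noise included.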